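**Retrosynthetic overview**
1. The C9 ester comes from acylation of the C9 alcohol. Ring C is bought as 3-methylfuran-2(5H)-one and joined last to the side-chain aldehyde by vinylogous aldol addition and elimination, which sets the Z alkene.
2. The C8 methyl group and the C7=C8 alkene come from a spiro enone (C8=O, C6=C7) by acetoxylation at C9, conjugate reduction with enol triflation, and methyl coupling. The enone alkene keeps the two arms of ring A distinct.
3. Key disconnection: the spiro enone comes from an acyclic keto aldehyde enoate. One base-triggered cascade closes ring A by aldol condensation and then ring B by vinylogous Michael addition (C5–C1).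
4. The acyclic chain comes from (S)-citronellal, methyl methacrylate (cross-metathesis) and methyl vinyl ketone (enamine Michael addition). The citronellal stereocentre (C4) controls C1, C5 and the side-chain carbon.
5. Ring order: A, then B, in the same flask. Ring C is not built.

Assumption: (S)-citronellal of high ee counts as a commercial chiral-pool material, and all names use one fixed spiro[4.5]decane numbering (C1 side-chain carbon, C4 methyl carbon, C5 spiro carbon, C6–C7–C8 the arm syn to the side chain, C9 oxygenated carbon, C10).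

**Step 1**
Reactants: 1 (S)-citronellal; 2 methyl methacrylate
Product: 3 methyl (2E,6S)-2,6-dimethyl-8-oxooct-2-enoate
Conditions: 2 (8 equiv, neat), second-generation Hoveyda–Grubbs catalyst (2 mol %), 90 °C, argon sweep
Reagents that add atoms: methyl methacrylate (2), C=C(C)C(=O)OC
Why: Olefin cross-metathesis exchanges the isopropylidene end of 1 for the methacrylate alkylidene; loss of volatile isobutene drives it, the trisubstituted enoate forms as the thermodynamic E isomer, and the stereocentre is untouched.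

**Step 2**
Reactants: 3 methyl (2E,6S)-2,6-dimethyl-8-oxooct-2-enoate; 4 methyl vinyl ketone
Product: 7 methyl (2S)-2-[(1R,4S,5S)-4-methyl-8-oxospiro[4.5]dec-6-en-1-yl]propanoate, via keto aldehyde 5 (not isolated), via 4-substituted cyclohexenone 6 (not isolated)
Conditions: 4 (1.5 equiv), Et2NSiMe3 (20 mol %), MeCN, 80 °C; evaporate; KOt-Bu (30 mol %), 4 Å MS, t-BuOH–THF, 0 °C to rt; AcOH quench
Reagents that add atoms: methyl vinyl ketone (4), C=CC(C)=O
Why: Proposed new method: a catalytic Stork-type enamine Michael addition gives 5, base closes ring A by Robinson-type aldol condensation to 6, and the extended dienolate of 6 can reach the tethered enoate only through its γ-carbon (5-exo-trig vinylogous Michael addition), which closes ring B; A(1,3) strain holds C4–H in the dienolate plane next to C6–H so the tether attacks the face that leaves the methyl group syn to the saturated C10 arm, the enoate stacks over the dienolate so the propanoate carbon ends syn to the vinylic C6 arm and trans to the methyl group, and the ester enolate is protonated anti to the new quaternary carbon (2S); the closest known reactions are the enamine Michael/aldol synthesis of 4-substituted cyclohexenones from citronellal and intramolecular γ-alkylation of cyclohexenone dienolates to spiro[4.5]decenones.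

**Step 3**
Reactants: 7 methyl (2S)-2-[(1R,4S,5S)-4-methyl-8-oxospiro[4.5]dec-6-en-1-yl]propanoate
Product: 8 methyl (2S)-2-[(1R,4S,5S,9S)-9-acetoxy-4-methyl-8-oxospiro[4.5]dec-6-en-1-yl]propanoate
Conditions: Mn(OAc)3 (3 equiv), benzene, 80 °C, Dean–Stark
Reagents that add atoms: manganese triacetate, CC(=O)[O-].CC(=O)[O-].CC(=O)[O-].[Mn+3]
Why: α'-Acetoxylation of an enone: C9 is the only enolisable carbon of the ketone, and acetate enters the face of C9 flanked by C1–H because the C4 methyl group covers the other face, which sets 9S.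

**Step 4**
Reactants: 8 methyl (2S)-2-[(1R,4S,5S,9S)-9-acetoxy-4-methyl-8-oxospiro[4.5]dec-6-en-1-yl]propanoate
Product: 10 methyl (2S)-2-[(1R,4S,5S,9S)-9-acetoxy-4-methyl-8-(trifluoromethylsulfonyloxy)spiro[4.5]dec-7-en-1-yl]propanoate, via lithium enolate 9 (not isolated)
Conditions: LiBH(s-Bu)3 (1.05 equiv), THF, −78 °C; then Comins reagent (1.2 equiv), −78 to −20 °C
Reagents that add atoms: N-(5-chloropyridin-2-yl)bis(trifluoromethanesulfonimide) (Comins reagent), O=S(=O)(N(c1ccc(Cl)cn1)S(=O)(=O)C(F)(F)F)C(F)(F)F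
Why: Conjugate hydride addition to the β-unsubstituted enone gives one regiodefined enolate that cannot equilibrate without a proton source, and fast O-sulfonylation at −78 °C (enolate trapping) outruns acetyl migration and fixes the alkene in the arm that was vinylic, so C5 and C9 are kept.

**Step 5**
Reactants: 10 methyl (2S)-2-[(1R,4S,5S,9S)-9-acetoxy-4-methyl-8-(trifluoromethylsulfonyloxy)spiro[4.5]dec-7-en-1-yl]propanoate
Product: 11 methyl (2S)-2-[(1R,4S,5S,9S)-9-acetoxy-4,8-dimethylspiro[4.5]dec-7-en-1-yl]propanoate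
Conditions: Me2Zn (0.8 equiv), Pd(PPh3)4 (5 mol %), THF, 0 °C to rt
Reagents that add atoms: dimethylzinc, C[Zn]C
Why: Negishi coupling: zerovalent palladium inserts into the alkenyl triflate much faster than it ionises the hindered allylic acetate, β-acetoxy elimination would need a six-membered cyclic allene, both esters tolerate the zinc reagent, and the alkene position is retained.

**Step 6**
Reactants: 11 methyl (2S)-2-[(1R,4S,5S,9S)-9-acetoxy-4,8-dimethylspiro[4.5]dec-7-en-1-yl]propanoate
Product: 12 (2S)-2-[(1R,4S,5S,9S)-9-hydroxy-4,8-dimethylspiro[4.5]dec-7-en-1-yl]propanal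
Conditions: i-Bu2AlH (3.2 equiv), CH2Cl2, −78 °C; MeOH quench at −78 °C; aqueous Rochelle salt
Reagents that add atoms: none
Why: Partial ester reduction: the acetate is cleaved to the aluminium alkoxide while the hindered methyl ester stops at the tetrahedral aluminium hemiacetal and releases the aldehyde only on quench, so neither C9 nor the α-carbon is touched.

**Step 7**
Reactants: 12 (2S)-2-[(1R,4S,5S,9S)-9-hydroxy-4,8-dimethylspiro[4.5]dec-7-en-1-yl]propanal; 13 3-phenylpropanoyl chloride
Product: 14 (1R,4S,5S,9S)-4,8-dimethyl-1-[(2S)-1-oxopropan-2-yl]spiro[4.5]dec-7-en-9-yl 3-phenylpropanoate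
Conditions: 13 (1.2 equiv), pyridine, DMAP (10 mol %), CH2Cl2, 0 °C
Reagents that add atoms: 3-phenylpropanoyl chloride (13), O=C(Cl)CCc1ccccc1
Why: DMAP-catalysed acylation of the allylic alcohol breaks no bond at C9 (retention), and the weak base at 0 °C does not enolise the α-branched aldehyde.

**Step 8**
Reactants: 14 (1R,4S,5S,9S)-4,8-dimethyl-1-[(2S)-1-oxopropan-2-yl]spiro[4.5]dec-7-en-9-yl 3-phenylpropanoate; 15 3-methylfuran-2(5H)-one
Product: 18 (1R,4S,5S,9S)-4,8-dimethyl-1-[(1Z,2S)-1-(4-methyl-5-oxofuran-2(5H)-ylidene)propan-2-yl]spiro[4.5]dec-7-en-9-yl 3-phenylpropanoate, via silyloxyfuran 16 (not isolated), via silyl aldol adduct 17 (not isolated)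
Conditions: 15, TBSOTf (1.1 equiv), Et3N (1.2 equiv), CH2Cl2, 0 °C; then 14, TBSOTf (10 mol %), −78 °C; then DBU (2 equiv), −78 °C to rt
Reagents that add atoms: 3-methylfuran-2(5H)-one (15), CC1=CCOC1=O; tert-butyldimethylsilyl triflate, CC(C)(C)[Si](C)(C)OS(=O)(=O)C(F)(F)F (its silyl group stays only in 16 and 17)
Why: Vinylogous Mukaiyama aldol addition at C5 of the silyloxyfuran followed by E1cB loss of silanolate gives the thermodynamically preferred Z-alkylidene butenolide (alkyl group syn to the ring oxygen), and the low-temperature aldol stage protects the α-stereocentre.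

**Compound list**
1 | (3S)-3,7-dimethyloct-6-enal, (S)-citronellal | C[C@@H](CCC=C(C)C)CC=O | starting material
2 | methyl methacrylate | C=C(C)C(=O)OC | starting material
3 | methyl (2E,6S)-2,6-dimethyl-8-oxooct-2-enoate | C[C@@H](CC/C=C(\C)C(=O)OC)CC=O | intermediate
4 | methyl vinyl ketone (but-3-en-2-one) | C=CC(C)=O | starting material
5 | methyl (2E,6S)-7-formyl-2,6-dimethyl-10-oxoundec-2-enoate (both C7 epimers) | C[C@@H](CC/C=C(\C)C(=O)OC)C(C=O)CCC(C)=O | intermediate
6 | methyl (2E,6S)-2-methyl-6-(4-oxocyclohex-2-en-1-yl)hept-2-enoate (both ring epimers) | C[C@@H](CC/C=C(\C)C(=O)OC)C1C=CC(=O)CC1 | intermediate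
7 | methyl (2S)-2-[(1R,4S,5S)-4-methyl-8-oxospiro[4.5]dec-6-en-1-yl]propanoate | COC(=O)[C@@H](C)[C@H]1CC[C@H](C)[C@@]12C=CC(=O)CC2 | intermediate
8 | methyl (2S)-2-[(1R,4S,5S,9S)-9-acetoxy-4-methyl-8-oxospiro[4.5]dec-6-en-1-yl]propanoate | COC(=O)[C@@H](C)[C@H]1CC[C@H](C)[C@@]12C=CC(=O)[C@@H](OC(C)=O)C2 | intermediate
9 | lithium C7=C8 enolate of the 6,7-dihydro derivative of 8 | COC(=O)[C@@H](C)[C@H]1CC[C@H](C)[C@@]12CC=C([O-])[C@@H](OC(C)=O)C2.[Li+] | intermediate
10 | methyl (2S)-2-[(1R,4S,5S,9S)-9-acetoxy-4-methyl-8-(trifluoromethylsulfonyloxy)spiro[4.5]dec-7-en-1-yl]propanoate | COC(=O)[C@@H](C)[C@H]1CC[C@H](C)[C@@]12CC=C(OS(=O)(=O)C(F)(F)F)[C@@H](OC(C)=O)C2 | intermediate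
11 | methyl (2S)-2-[(1R,4S,5S,9S)-9-acetoxy-4,8-dimethylspiro[4.5]dec-7-en-1-yl]propanoate | COC(=O)[C@@H](C)[C@H]1CC[C@H](C)[C@@]12CC=C(C)[C@@H](OC(C)=O)C2 | intermediate
12 | (2S)-2-[(1R,4S,5S,9S)-9-hydroxy-4,8-dimethylspiro[4.5]dec-7-en-1-yl]propanal | O=C[C@@H](C)[C@H]1CC[C@H](C)[C@@]12CC=C(C)[C@@H](O)C2 | intermediate
13 | 3-phenylpropanoyl chloride | O=C(Cl)CCc1ccccc1 | starting material
14 | (1R,4S,5S,9S)-4,8-dimethyl-1-[(2S)-1-oxopropan-2-yl]spiro[4.5]dec-7-en-9-yl 3-phenylpropanoate | O=C[C@@H](C)[C@H]1CC[C@H](C)[C@@]12CC=C(C)[C@@H](OC(=O)CCc3ccccc3)C2 | intermediate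
15 | 3-methylfuran-2(5H)-one | CC1=CCOC1=O | starting material
16 | tert-butyl(dimethyl)[(3-methylfuran-2-yl)oxy]silane | Cc1ccoc1O[Si](C)(C)C(C)(C)C | intermediate
17 | (1R,4S,5S,9S)-1-{(2S)-1-[tert-butyl(dimethyl)silyloxy]-1-(4-methyl-5-oxo-2,5-dihydrofuran-2-yl)propan-2-yl}-4,8-dimethylspiro[4.5]dec-7-en-9-yl 3-phenylpropanoate (mixture at the two new carbons) | CC1=CC(OC1=O)C(O[Si](C)(C)C(C)(C)C)[C@@H](C)[C@H]2CC[C@H](C)[C@@]23CC=C(C)[C@@H](OC(=O)CCc4ccccc4)C3 | intermediate
18 | (1R,4S,5S,9S)-4,8-dimethyl-1-[(1Z,2S)-1-(4-methyl-5-oxofuran-2(5H)-ylidene)propan-2-yl]spiro[4.5]dec-7-en-9-yl 3-phenylpropanoate (CNP0260277.1) | CC1=C/C(=C/[C@@H](C)[C@H]2CC[C@H](C)[C@@]23CC=C(C)[C@@H](OC(=O)CCc2ccccc2)C3)OC1=O | target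

**Step count and risks**
Total step count: 8. Longest linear sequence: 8 (1 to 18).

The steps most likely to fail are steps 2, 4 and 3.

**Step 2.** The γ-attack of a tertiary dienolate carbon on a trisubstituted enoate may stall at 6 or give a poor diastereomer ratio. The fallback sets out from 3 and comes back at 7. Ring B is closed first under neutral enamine conditions. Stoichiometric pyrrolidine gives the pyrrolidine enamine F1, which cyclises onto the enoate in refluxing MeCN and is hydrolysed to the formyl ester F2. F2 is converted into the exocyclic piperidine enamine F3, in which C5 is flat. F3 takes up 4 from the face anti to the propanoate side chain, and aqueous AcOH/NaOAc then closes ring A by aldol condensation to give 7.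

**Step 4.** The acetoxy group activates the ketone towards 1,2-reduction, and the acetyl group may shift from O9 to the enolate oxygen in 9. The fallback sets out from 8 and comes back at 10. Hydrogenation (H2, Pd/C, EtOAc) saturates C6=C7 to give the acetoxy ketone F5, in which the acetoxy group rather than the alkene tells the two arms apart. Tf2O with 2,6-di-tert-butyl-4-methylpyridine in CH2Cl2 then enolises away from the electron-poor C9 without any free enolate and gives 10.

**Step 3.** The face selectivity at C9 rests only on a steric argument, and the hot reaction may epimerise C9. The fallback sets out from 7 and comes back at 8. The kinetic lithium dienolate (LiHMDS, THF, −78 °C) is hydroxylated with the matched enantiomer of (camphorsulfonyl)oxaziridine to give the hydroxy enone F4 under reagent-reinforced kinetic control. Ac2O/pyridine then gives 8.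

**Further compounds**
F1 | step 2 | methyl (2E,6S,7E)-2,6-dimethyl-8-(pyrrolidin-1-yl)octa-2,7-dienoate | C[C@@H](CC/C=C(\C)C(=O)OC)/C=C/N1CCCC1
F2 | step 2 | methyl (2S)-2-[(1S,3S)-2-formyl-3-methylcyclopentyl]propanoate (both C2 epimers) | COC(=O)[C@@H](C)[C@H]1CC[C@H](C)C1C=O
F3 | step 2 | methyl (2S)-2-[(1R,3S)-3-methyl-2-(piperidin-1-ylmethylidene)cyclopentyl]propanoate | COC(=O)[C@@H](C)[C@H]1CC[C@H](C)C1=CN2CCCCC2
F4 | step 3 | methyl (2S)-2-[(1R,4S,5S,9S)-9-hydroxy-4-methyl-8-oxospiro[4.5]dec-6-en-1-yl]propanoate | COC(=O)[C@@H](C)[C@H]1CC[C@H](C)[C@@]12C=CC(=O)[C@@H](O)C2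
F5 | step 4 | methyl (2S)-2-[(1R,4S,5S,9S)-9-acetoxy-4-methyl-8-oxospiro[4.5]decan-1-yl]propanoate | COC(=O)[C@@H](C)[C@H]1CC[C@H](C)[C@@]12CCC(=O)[C@@H](OC(C)=O)C2
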